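The meeting opened on the epsilon run, whose highest reading of isomer of the product, 10.4%, stood at its last time, 2.50 h.

- epsilon: substrate 0.17 M; reagent 0.99 M; run made earlier
- flask: substrate 0.33 M; reagent 0.990 M; time 25 h

epsilon run (percent of the substrate charged)

| time / h | isomer of the product / % | target / % |
|---|---|---|
| 0.200 | 1.7 | 6.5 |
| 0.500 | 4.6 | 8.4 |
| 1.00 | 8.6 | 5.1 |
| 2.50 | 10.4 | 1.2 |

(each reading ± 0.3 percentage points)

- time up to 25 h at which isomer of the product stands highest
- the amount of isomer of the product, in percent of the substrate charged, at that time

The forecaster argued that target forms fast and likely passes into isomer of the product, and that the flask charges reagent at the same concentration as the epsilon run. The forecast therefore held that “pseudo-first-order timing should hold”, and it gave 2.2 h (range 1.4 h to 4.5 h) and 10% (range 6.5% to 12.5%).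

I replied that reagent concentration sets the clock while it stays nearly constant, and asked the meeting to watch 3.00 in the flask: the reagent equivalents, reagent charged per substrate charged. The epsilon run had 5.82, more than the flask. As a trial, I took two reagent used per substrate, which leaves 33.3% of the reagent charge in the flask against 65.7% in the epsilon run. I therefore expected the flask's clock to slow as reagent falls, and its peak to come later than the forecast's time.

The flask gives 12.4% of isomer of the product at 2.49 h, inside both ranges, and this is the scheme:

    substrate + reagent → intermediate + by-product (k = 0.0470 /M/min)
    crystals ⇌ by-product, rate k2*(cs2 - [by-product]) while solid is left; crystals form when [by-product] > cs2 (solubility = 8.30 mM, k = 0.880 /min)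
    intermediate ⇌ target (K = 0.360, k = 0.160 /min)
    intermediate ⇌ isomer of the product (K = 2.10, k = 0.00640 /min)
    reagent + target → over-reaction product (k = 0.180 /M/min)

In the flask at 0.279 h, target falls back 3.1 times faster than it goes on to over-reaction product. By 2.49 h the flask holds 77.9% of over-reaction product, with reagent at 41.4% of its charge. At 25.0 h the flask keeps 34% of its reagent, against the trial 33.3%. The neighbour charged with 0.25 M of reagent has 0.758 equivalents; at 25.0 h its reagent, the limiting reagent there, stands at 0%, its substrate at 41% and its isomer of the product at 25.2%.

The numbers in the tables were computed for an exercise.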